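**Plan**
- Retrosynthesis cuts, in order: the three O‑benzyl bonds; ring C of the flavonol (O‑1–C‑2 bond and 3‑OH) back to a 2'‑hydroxychalcone; the chalcone C=C back to a benzodioxane aldehyde and a ring A acetophenone; the C‑2–C‑3 bond of the 1,4‑benzodioxane; the two ArO–CH2 bonds of a catechol bis‑ether.
- Forward: methyl 3,4‑dihydroxybenzoate is benzylated at its 3‑oxygen (later O‑4) and acylmethylated at its 4‑oxygen (later O‑1). The dioxane ring is then closed by C‑2–C‑3 bond formation, the ester is taken to the aldehyde, and chalcone, ring C and debenzylation follow.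
- Enabling feature: C‑3 is benzylic to the guaiacyl ring (para to its oxygen) and α to O‑4, so in the open precursor its CH2 is a hydride donor like a dialkoxybenzyl ether. C‑2 is α to O‑1 and to the carbon that becomes CH2OH; held at the acyl level on a chiral oxazolidinone, it is an enolate carbon.
- Stereochemistry: C‑2 comes from the (S)‑4‑benzyloxazolidinone, whose reductive removal also delivers the CH2OH. C‑3 is set trans to C‑2 in the ring‑closing transition state and is also the thermodynamic isomer. No later step touches either centre.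

Key step: step 4

Assumption: the chlorotitanium enolate of the N‑(aryloxyacetyl)oxazolidinone reacts as the chelated Z‑enolate, as its propionyl and alkoxyacetyl relatives do with cationic electrophiles.

**Step 1**
Reactants: 1 4‑(benzyloxy)‑3‑methoxybenzyl alcohol
Product: 2 4‑(benzyloxy)‑3‑methoxybenzyl chloride
Conditions: SOCl2 (1.2 equiv), CH2Cl2, 0 °C to rt; used crude
Reagents that add atoms: thionyl chloride, O=S(Cl)Cl
Why: Chlorodehydroxylation of an electron‑rich benzylic alcohol through its chlorosulfite, under which the aryl benzyl ether is inert.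

**Step 2**
Reactants: 3 methyl 3,4‑dihydroxybenzoate; 2 4‑(benzyloxy)‑3‑methoxybenzyl chloride
Product: 4 methyl 3‑{[4‑(benzyloxy)‑3‑methoxybenzyl]oxy}‑4‑hydroxybenzoate
Conditions: NaH (2.05 equiv), DMSO, rt; then 2 (1.0 equiv), rt; aq. NH4Cl
Reagents that add atoms: none
Why: Williamson etherification of the catechol dianion, in which the 4‑oxide is delocalised into the para ester so that the 3‑oxide is the more nucleophilic site and takes the single equivalent of benzylic chloride, which fixes the silybin (not isosilybin) regiochemistry.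

**Step 3**
Reactants: 4 methyl 3‑{[4‑(benzyloxy)‑3‑methoxybenzyl]oxy}‑4‑hydroxybenzoate; 5 (S)‑4‑benzyl‑3‑(chloroacetyl)‑1,3‑oxazolidin‑2‑one
Product: 6 methyl 4‑{2‑[(4S)‑4‑benzyl‑2‑oxo‑1,3‑oxazolidin‑3‑yl]‑2‑oxoethoxy}‑3‑{[4‑(benzyloxy)‑3‑methoxybenzyl]oxy}benzoate
Conditions: K2CO3 (1.5 equiv), NaI (0.2 equiv), acetone, 40 °C
Reagents that add atoms: none
Why: Finkelstein‑assisted Williamson alkylation, in which the weakly nucleophilic 4‑phenoxide attacks the soft CH2–X carbon of the α‑halo imide and not its carbonyl groups, and the stereocentre of the auxiliary is not touched.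

**Step 4**
Reactants: 6 methyl 4‑{2‑[(4S)‑4‑benzyl‑2‑oxo‑1,3‑oxazolidin‑3‑yl]‑2‑oxoethoxy}‑3‑{[4‑(benzyloxy)‑3‑methoxybenzyl]oxy}benzoate
Product: 9 methyl (2R,3S)‑2‑{[(4S)‑4‑benzyl‑2‑oxo‑1,3‑oxazolidin‑3‑yl]carbonyl}‑3‑[4‑(benzyloxy)‑3‑methoxyphenyl]‑2,3‑dihydro‑1,4‑benzodioxine‑6‑carboxylate, via hydroquinone mixed acetal 7 (not isolated), via chlorotitanium Z‑enolate oxocarbenium chloride 8 (not isolated)
Conditions: DDQ (1.05 equiv), 4 Å MS, CH2Cl2, 0 °C to rt; then −78 °C, TiCl4 (2.2 equiv), i‑Pr2NEt (2.5 equiv), −78 to −40 °C; aq. NH4Cl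
Reagents that add atoms: none
Why: Proposed new method: DDQ abstracts hydride from the C‑3 methylene of 6 (a 3,4‑dialkoxybenzyl aryl ether, the motif that makes such ethers DDQ‑labile) and the aryloxy‑benzylic oxocarbenium ion is stored as its hydroquinone adduct 7; TiCl4 then re‑ionises 7 and, with i‑Pr2NEt, turns the glycolyl imide into the chelated Z‑chlorotitanium enolate 8, whose α‑carbon attacks the E‑oxocarbenium carbon to form the C‑2–C‑3 bond. The closest known reactions are DDQ‑mediated oxidative C–H cyclisations of benzylic ethers onto tethered enol nucleophiles and the SN1‑type additions of titanium enolates of chiral N‑acyl oxazolidinones to acetals, orthoesters and chloromethyl ethers. The ring closes in the 6‑(enolexo)‑endo‑trig mode through a half‑chair in which O‑1, C‑8a, C‑4a and O‑4 stay in the arene plane. C‑2 is set by the auxiliary: in the titanium chelate the C‑4 benzyl group of the (S)‑oxazolidinone covers one enolate face, so the cation adds anti to it and should give 2R in the imide (2S after reduction); C‑3 is set relative to C‑2 by the E‑oxocarbenium geometry and the pseudo‑diequatorial placement of the aryl and acyl groups, which should give the trans (3S) isomer, also the thermodynamic one. The step needs hydride abstraction at the dialkoxybenzyl CH2 only (the plain benzyl ether and the benzyl of the auxiliary lack the para‑oxygen donor), complete consumption of DDQ before enolisation, and C‑ rather than O‑alkylation of the enolate (O‑attack would need an eight‑membered ring).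

**Step 5**
Reactants: 9 methyl (2R,3S)‑2‑{[(4S)‑4‑benzyl‑2‑oxo‑1,3‑oxazolidin‑3‑yl]carbonyl}‑3‑[4‑(benzyloxy)‑3‑methoxyphenyl]‑2,3‑dihydro‑1,4‑benzodioxine‑6‑carboxylate
Product: 10 {(2S,3S)‑3‑[4‑(benzyloxy)‑3‑methoxyphenyl]‑2,3‑dihydro‑1,4‑benzodioxine‑2,6‑diyl}dimethanol
Conditions: LiBH4 (6 equiv), MeOH (6 equiv), THF, 0 °C, then 45 °C
Reagents that add atoms: none
Why: Reductive cleavage of the N‑acyl oxazolidinone at its exocyclic carbonyl, fast at 0 °C so that C‑2 should not epimerise, followed by LiBH4/MeOH reduction of the aryl methyl ester on warming, gives both primary alcohols in one operation.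

**Step 6**
Reactants: 10 {(2S,3S)‑3‑[4‑(benzyloxy)‑3‑methoxyphenyl]‑2,3‑dihydro‑1,4‑benzodioxine‑2,6‑diyl}dimethanol
Product: 11 (2S,3S)‑3‑[4‑(benzyloxy)‑3‑methoxyphenyl]‑2‑(hydroxymethyl)‑2,3‑dihydro‑1,4‑benzodioxine‑6‑carbaldehyde
Conditions: activated MnO2 (15 equiv), CH2Cl2, rt
Reagents that add atoms: none
Why: Activated MnO2 oxidises benzylic alcohols chemoselectively, so the arene CH2OH should give the aldehyde while the aliphatic hydroxymethyl group at C‑2 stays.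

**Step 7**
Reactants: 12 1‑(2,4,6‑trihydroxyphenyl)ethanone
Product: 13 1‑[2,4‑bis(benzyloxy)‑6‑hydroxyphenyl]ethanone
Conditions: BnBr (2.05 equiv), K2CO3 (2.2 equiv), DMF, 0 °C to rt
Reagents that add atoms: benzyl bromide, BrCc1ccccc1
Why: Williamson benzylation in which the hydroxyl hydrogen‑bonded to the ketone is the least reactive, so two equivalents of BnBr should give the bis‑ether with one ortho OH left free.

**Step 8**
Reactants: 11 (2S,3S)‑3‑[4‑(benzyloxy)‑3‑methoxyphenyl]‑2‑(hydroxymethyl)‑2,3‑dihydro‑1,4‑benzodioxine‑6‑carbaldehyde; 13 1‑[2,4‑bis(benzyloxy)‑6‑hydroxyphenyl]ethanone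
Product: 14 (2E)‑1‑[2,4‑bis(benzyloxy)‑6‑hydroxyphenyl]‑3‑{(2S,3S)‑3‑[4‑(benzyloxy)‑3‑methoxyphenyl]‑2‑(hydroxymethyl)‑2,3‑dihydro‑1,4‑benzodioxin‑6‑yl}prop‑2‑en‑1‑one
Conditions: KOH (50 % aq., 10 equiv), EtOH/THF, rt
Reagents that add atoms: none
Why: Claisen–Schmidt aldol condensation of the ketone enolate of 13 with the non‑enolisable aldehyde 11 and E1cB loss of water to the conjugated (E)‑chalcone, under which neither benzodioxane stereocentre is acidic.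

**Step 9**
Reactants: 14 (2E)‑1‑[2,4‑bis(benzyloxy)‑6‑hydroxyphenyl]‑3‑{(2S,3S)‑3‑[4‑(benzyloxy)‑3‑methoxyphenyl]‑2‑(hydroxymethyl)‑2,3‑dihydro‑1,4‑benzodioxin‑6‑yl}prop‑2‑en‑1‑one
Product: 15 5,7‑bis(benzyloxy)‑2‑{(2S,3S)‑3‑[4‑(benzyloxy)‑3‑methoxyphenyl]‑2‑(hydroxymethyl)‑2,3‑dihydro‑1,4‑benzodioxin‑6‑yl}‑3‑hydroxy‑4H‑chromen‑4‑one
Conditions: H2O2 (30 % aq., 5 equiv), NaOH (2 M aq.), MeOH/THF, 0 °C to rt
Reagents that add atoms: hydrogen peroxide, OO
Why: Algar–Flynn–Oyamada oxidation, in which alkaline H2O2 attacks the enone, the 2'‑phenoxide closes ring C at the β‑carbon to the dihydroflavonol, and this is oxidised on to the flavonol under the same conditions.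

**Step 10**
Reactants: 15 5,7‑bis(benzyloxy)‑2‑{(2S,3S)‑3‑[4‑(benzyloxy)‑3‑methoxyphenyl]‑2‑(hydroxymethyl)‑2,3‑dihydro‑1,4‑benzodioxin‑6‑yl}‑3‑hydroxy‑4H‑chromen‑4‑one
Product: 16 2,3‑dehydrosilybin B, 3,5,7‑trihydroxy‑2‑[(2S,3S)‑3‑(4‑hydroxy‑3‑methoxyphenyl)‑2‑(hydroxymethyl)‑2,3‑dihydro‑1,4‑benzodioxin‑6‑yl]‑4H‑chromen‑4‑one
Conditions: H2 (1 atm), Pd/C (10 wt %), THF/MeOH, rt, stopped when the benzyl ethers are consumed
Reagents that add atoms: none
Why: Hydrogenolysis of the three aryl benzyl ethers on Pd/C, which should be much faster than cleavage of the cyclic, secondary C‑3–O‑4 bond or reduction of the chromone double bond.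

**Compound list**
1 | 4‑(benzyloxy)‑3‑methoxybenzyl alcohol | COc1cc(CO)ccc1OCc1ccccc1 | starting material
2 | 4‑(benzyloxy)‑3‑methoxybenzyl chloride | COc1cc(CCl)ccc1OCc1ccccc1 | intermediate
3 | methyl 3,4‑dihydroxybenzoate | COC(=O)c1ccc(O)c(O)c1 | starting material
4 | methyl 3‑{[4‑(benzyloxy)‑3‑methoxybenzyl]oxy}‑4‑hydroxybenzoate | COC(=O)c1ccc(O)c(OCc2ccc(OCc3ccccc3)c(OC)c2)c1 | intermediate
5 | (S)‑4‑benzyl‑3‑(chloroacetyl)‑1,3‑oxazolidin‑2‑one | O=C1OC[C@H](Cc2ccccc2)N1C(=O)CCl | starting material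
6 | methyl 4‑{2‑[(4S)‑4‑benzyl‑2‑oxo‑1,3‑oxazolidin‑3‑yl]‑2‑oxoethoxy}‑3‑{[4‑(benzyloxy)‑3‑methoxybenzyl]oxy}benzoate | COC(=O)c1ccc(OCC(=O)N2C(=O)OC[C@@H]2Cc2ccccc2)c(OCc2ccc(OCc3ccccc3)c(OC)c2)c1 | intermediate
7 | methyl 4‑{2‑[(4S)‑4‑benzyl‑2‑oxo‑1,3‑oxazolidin‑3‑yl]‑2‑oxoethoxy}‑3‑{[4‑(benzyloxy)‑3‑methoxyphenyl](2,3‑dichloro‑5,6‑dicyano‑4‑hydroxyphenoxy)methoxy}benzoate, both epimers at the acetal carbon | COC(=O)c1ccc(OCC(=O)N2C(=O)OC[C@@H]2Cc2ccccc2)c(OC(Oc2c(Cl)c(Cl)c(O)c(C#N)c2C#N)c2ccc(OCc3ccccc3)c(OC)c2)c1 | intermediate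
8 | trichlorotitanium Z‑enolate of 6 carrying the O‑aryl oxocarbenium ion at C‑3, chloride salt | COC(=O)c1ccc(O/C=C(\O[Ti](Cl)(Cl)Cl)N2C(=O)OC[C@@H]2Cc2ccccc2)c([O+]=Cc2ccc(OCc3ccccc3)c(OC)c2)c1.[Cl-] | intermediate
9 | methyl (2R,3S)‑2‑{[(4S)‑4‑benzyl‑2‑oxo‑1,3‑oxazolidin‑3‑yl]carbonyl}‑3‑[4‑(benzyloxy)‑3‑methoxyphenyl]‑2,3‑dihydro‑1,4‑benzodioxine‑6‑carboxylate | COc1cc([C@@H]2Oc3cc(C(=O)OC)ccc3O[C@H]2C(=O)N4C(=O)OC[C@@H]4Cc5ccccc5)ccc1OCc1ccccc1 | intermediate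
10 | {(2S,3S)‑3‑[4‑(benzyloxy)‑3‑methoxyphenyl]‑2,3‑dihydro‑1,4‑benzodioxine‑2,6‑diyl}dimethanol | COc1cc([C@@H]2Oc3cc(CO)ccc3O[C@H]2CO)ccc1OCc1ccccc1 | intermediate
11 | (2S,3S)‑3‑[4‑(benzyloxy)‑3‑methoxyphenyl]‑2‑(hydroxymethyl)‑2,3‑dihydro‑1,4‑benzodioxine‑6‑carbaldehyde | COc1cc([C@@H]2Oc3cc(C=O)ccc3O[C@H]2CO)ccc1OCc1ccccc1 | intermediate
12 | 1‑(2,4,6‑trihydroxyphenyl)ethanone | CC(=O)c1c(O)cc(O)cc1O | starting material
13 | 1‑[2,4‑bis(benzyloxy)‑6‑hydroxyphenyl]ethanone | CC(=O)c1c(O)cc(OCc2ccccc2)cc1OCc1ccccc1 | intermediate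
14 | (2E)‑1‑[2,4‑bis(benzyloxy)‑6‑hydroxyphenyl]‑3‑{(2S,3S)‑3‑[4‑(benzyloxy)‑3‑methoxyphenyl]‑2‑(hydroxymethyl)‑2,3‑dihydro‑1,4‑benzodioxin‑6‑yl}prop‑2‑en‑1‑one | COc1cc([C@@H]2Oc3cc(/C=C/C(=O)c4c(O)cc(OCc5ccccc5)cc4OCc4ccccc4)ccc3O[C@H]2CO)ccc1OCc1ccccc1 | intermediate
15 | 5,7‑bis(benzyloxy)‑2‑{(2S,3S)‑3‑[4‑(benzyloxy)‑3‑methoxyphenyl]‑2‑(hydroxymethyl)‑2,3‑dihydro‑1,4‑benzodioxin‑6‑yl}‑3‑hydroxy‑4H‑chromen‑4‑one | COc1cc([C@@H]2Oc3cc(-c4oc5cc(OCc6ccccc6)cc(OCc6ccccc6)c5c(=O)c4O)ccc3O[C@H]2CO)ccc1OCc1ccccc1 | intermediate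
16 | 2,3‑dehydrosilybin B | COc1cc([C@@H]2Oc3cc(-c4oc5cc(O)cc(O)c5c(=O)c4O)ccc3O[C@H]2CO)ccc1O | target

**Step count**
Total steps: 10. Longest linear sequence: 9 (steps 1 to 6 and 8 to 10); step 7 is a one‑step side branch.

**Steps most likely to fail**

Step 4 (proposed new method). Hydride abstraction from an aryl (not alkyl) dialkoxybenzyl ether may be slow or unselective. The cation may be lost by reduction or arene alkylation before the enolate is formed. Facial control by the auxiliary may be poor when the electrophile is tethered through the α‑oxygen. The fallback uses known chemistry and closes the ring by C–O instead of C–C bond formation; it sets out from 4 and returns at 10. Phenol 4 is alkylated with (R)‑4‑benzyl‑3‑(chloroacetyl)‑1,3‑oxazolidin‑2‑one, the commercial enantiomer of 5 (K2CO3, NaI, acetone), to give methyl 4‑{2‑[(4R)‑4‑benzyl‑2‑oxo‑1,3‑oxazolidin‑3‑yl]‑2‑oxoethoxy}‑3‑{[4‑(benzyloxy)‑3‑methoxybenzyl]oxy}benzoate F1. An Evans syn‑aldol reaction (Bu2BOTf, i‑Pr2NEt, CH2Cl2, −78 to 0 °C) with commercial 4‑(benzyloxy)‑3‑methoxybenzaldehyde should give the syn aldol methyl 4‑{[(1R,2S)‑1‑{[(4R)‑4‑benzyl‑2‑oxo‑1,3‑oxazolidin‑3‑yl]carbonyl}‑2‑[4‑(benzyloxy)‑3‑methoxyphenyl]‑2‑hydroxyethyl]oxy}‑3‑{[4‑(benzyloxy)‑3‑methoxybenzyl]oxy}benzoate F2. The boron enolate reacts on the enolate face opposite to that used by the chelated titanium enolate, hence the enantiomeric auxiliary. TFA with 1,3,5‑trimethoxybenzene in CH2Cl2 at 0 °C ionises both electron‑rich benzylic C–O bonds. The benzyl group on the 3‑oxygen passes to the scavenger and the freed phenol closes onto the benzylic cation to the trans‑benzodioxane methyl (2R,3S)‑2‑{[(4R)‑4‑benzyl‑2‑oxo‑1,3‑oxazolidin‑3‑yl]carbonyl}‑3‑[4‑(benzyloxy)‑3‑methoxyphenyl]‑2,3‑dihydro‑1,4‑benzodioxine‑6‑carboxylate F3. LiBH4/MeOH as in step 5 then gives 10.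

Step 2. The dianion may be alkylated at the wrong oxygen, at both oxygens or at carbon, and dimsyl sodium may attack the methyl ester. The fallback replaces kinetic discrimination by a protecting‑group sequence; it sets out from 3 and returns at 4. The more acidic 4‑OH of 3 is allylated (allyl bromide, NaHCO3, NaI, DMF, 40 °C) to methyl 4‑(allyloxy)‑3‑hydroxybenzoate F4. The remaining phenol is alkylated with 2 (K2CO3, DMF) to methyl 4‑(allyloxy)‑3‑{[4‑(benzyloxy)‑3‑methoxybenzyl]oxy}benzoate F5. Pd(PPh3)4 (zerovalent palladium) with morpholine in THF removes the allyl group to give 4.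

Step 9. In chalcones with a 6'‑alkoxy group the phenoxide may close at the α‑carbon and divert the oxidation to the aurone, and alkaline peroxide may cleave the enone. The fallback separates ring closure from C‑3 hydroxylation; it sets out from 14 and returns at 15. I2 (cat.) in DMSO at 110 °C cyclises and dehydrogenates 14 to the flavone 5,7‑bis(benzyloxy)‑2‑{(2S,3S)‑3‑[4‑(benzyloxy)‑3‑methoxyphenyl]‑2‑(hydroxymethyl)‑2,3‑dihydro‑1,4‑benzodioxin‑6‑yl}‑4H‑chromen‑4‑one F6. Dimethyldioxirane in acetone/CH2Cl2 at 0 °C epoxidises the C‑2–C‑3 double bond to the 2,3‑epoxyflavanone F7, a mixture of epoxide diastereomers. TsOH (cat.) opens it to 15.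

**Further compounds**
F1 | step 4 | methyl 4‑{2‑[(4R)‑4‑benzyl‑2‑oxo‑1,3‑oxazolidin‑3‑yl]‑2‑oxoethoxy}‑3‑{[4‑(benzyloxy)‑3‑methoxybenzyl]oxy}benzoate | COC(=O)c1ccc(OCC(=O)N2C(=O)OC[C@H]2Cc2ccccc2)c(OCc2ccc(OCc3ccccc3)c(OC)c2)c1
F2 | step 4 | methyl 4‑{[(1R,2S)‑1‑{[(4R)‑4‑benzyl‑2‑oxo‑1,3‑oxazolidin‑3‑yl]carbonyl}‑2‑[4‑(benzyloxy)‑3‑methoxyphenyl]‑2‑hydroxyethyl]oxy}‑3‑{[4‑(benzyloxy)‑3‑methoxybenzyl]oxy}benzoate | COC(=O)c1ccc(O[C@H]([C@@H](O)c2ccc(OCc3ccccc3)c(OC)c2)C(=O)N2C(=O)OC[C@H]2Cc2ccccc2)c(OCc2ccc(OCc3ccccc3)c(OC)c2)c1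
F3 | step 4 | methyl (2R,3S)‑2‑{[(4R)‑4‑benzyl‑2‑oxo‑1,3‑oxazolidin‑3‑yl]carbonyl}‑3‑[4‑(benzyloxy)‑3‑methoxyphenyl]‑2,3‑dihydro‑1,4‑benzodioxine‑6‑carboxylate | COc1cc([C@@H]2Oc3cc(C(=O)OC)ccc3O[C@H]2C(=O)N4C(=O)OC[C@H]4Cc5ccccc5)ccc1OCc1ccccc1
F4 | step 2 | methyl 4‑(allyloxy)‑3‑hydroxybenzoate | COC(=O)c1ccc(OCC=C)c(O)c1
F5 | step 2 | methyl 4‑(allyloxy)‑3‑{[4‑(benzyloxy)‑3‑methoxybenzyl]oxy}benzoate | COC(=O)c1ccc(OCC=C)c(OCc2ccc(OCc3ccccc3)c(OC)c2)c1
F6 | step 9 | 5,7‑bis(benzyloxy)‑2‑{(2S,3S)‑3‑[4‑(benzyloxy)‑3‑methoxyphenyl]‑2‑(hydroxymethyl)‑2,3‑dihydro‑1,4‑benzodioxin‑6‑yl}‑4H‑chromen‑4‑one | COc1cc([C@@H]2Oc3cc(-c4cc(=O)c5c(OCc6ccccc6)cc(OCc6ccccc6)cc5o4)ccc3O[C@H]2CO)ccc1OCc1ccccc1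
F7 | step 9 | 2,3‑epoxide of F6 (5,7‑bis(benzyloxy)‑2,3‑epoxyflavanone bearing the same benzodioxane) | COc1cc([C@@H]2Oc3cc(C45OC4C(=O)c4c(OCc6ccccc6)cc(OCc6ccccc6)cc4O5)ccc3O[C@H]2CO)ccc1OCc1ccccc1
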